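**Retrosynthetic overview**

1. Target ⇐ its methyl ester ⇐ C5–C1′ bond, made by a stereoretentive 1,2-shift of ring carbon C5 from boron to the dienyl carbon (boronate 1,2-metallate rearrangement) between a tertiary C5 boronic ester and a (1E,3E)-dienyl iodide built from phenylacetylene.
2. Tertiary boronic ester ⇐ trans-fused hydrindenone by face-selective conjugate borylation, enol triflation and methylation (C6=C7, C7–Me).
3. Cyclopentene ring (formed second) ⇐ ring-closing metathesis of a trans-5,6-dialkenyl cyclohexenone; the two alkenyl arms come from cuprate addition and Ir-allylation on a 4,4-disubstituted cyclohexadienone.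
4. Six-membered ring (formed first) ⇐ asymmetric Robinson annulation of methyl 2-methylacetoacetate with methyl vinyl ketone, then dehydrogenation; the quaternary centre set here steers all later centres.

Assumption: bicyclic compounds carry 1H-indene locants (ester carbon C4, boron/dienyl carbon C5), organometallic species are written as σ-bonded monomers, and in the catalyst-controlled steps 2 and 5 the catalyst antipode that gives the drawn configuration is used.

**Route**

Step 1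
Reactants: 1 methyl acetoacetate (methyl 3-oxobutanoate)
Product: 2 methyl 2-methyl-3-oxobutanoate (racemic, configurationally labile)
Conditions: MeI (1.05 equiv), K2CO3, acetone, reflux
Reagents that add atoms: iodomethane, CI
Why: Acetoacetic ester C-alkylation under carbonate conditions gives the monomethyl compound; the new centre is labile and is fixed in step 2.

Step 2
Reactants: 2 methyl 2-methyl-3-oxobutanoate; 3 but-3-en-2-one (methyl vinyl ketone)
Product: 5 methyl (1R)-1,2-dimethyl-4-oxocyclohex-2-ene-1-carboxylate, via methyl (2R)-2-acetyl-2-methyl-5-oxohexanoate 4 (not isolated)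
Conditions: bifunctional 6′-OH cinchona catalyst (10 mol %), CH2Cl2, −24 °C; then pyrrolidine/AcOH (30 mol %), toluene, 60 °C
Reagents that add atoms: none
Why: Catalytic asymmetric Michael addition of the α-methyl β-keto ester to the enone sets the quaternary centre (R, catalyst control), and the Robinson annulation is completed by enamine aldol condensation of the unhindered methyl ketone onto the acetyl group.

Step 3
Reactants: 5 methyl (1R)-1,2-dimethyl-4-oxocyclohex-2-ene-1-carboxylate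
Product: 6 methyl (1R)-1,2-dimethyl-4-oxocyclohexa-2,5-diene-1-carboxylate
Conditions: IBX (2 equiv), DMSO/fluorobenzene, 70 °C
Reagents that add atoms: none
Why: IBX α′,β′-dehydrogenation of the enone (Nicolaou oxidation) gives the cross-conjugated dienone; the quaternary C1 blocks aromatisation and is untouched.

Step 4
Reactants: 6 methyl (1R)-1,2-dimethyl-4-oxocyclohexa-2,5-diene-1-carboxylate; 7 2-bromobut-1-ene
Product: 9 methyl (1R,6R)-6-(but-1-en-2-yl)-1,2-dimethyl-4-[(trimethylsilyl)oxy]cyclohexa-2,4-diene-1-carboxylate, via (but-1-en-2-yl)magnesium bromide 8 (not isolated)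
Conditions: Mg, THF, 40 °C; then 6, CuBr·SMe2 (10 mol %), TMSCl, HMPA, THF, −78 °C
Reagents that add atoms: chlorotrimethylsilane, C[Si](C)(C)Cl
Why: TMSCl-accelerated Cu-catalysed conjugate addition of the alkenyl Grignard goes to the unsubstituted β-carbon C6 and anti to the neighbouring C1 ester, so the butenyl group ends cis to the C1 methyl (C6 = R), and silylation fixes the enolate regiochemistry.

Step 5
Reactants: 9 methyl (1R,6R)-6-(but-1-en-2-yl)-1,2-dimethyl-4-[(trimethylsilyl)oxy]cyclohexa-2,4-diene-1-carboxylate; 10 (E)-but-2-en-1-yl acetate (crotyl acetate)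
Product: 11 methyl (1R,5S,6R)-6-(but-1-en-2-yl)-5-[(2R)-but-3-en-2-yl]-1,2-dimethyl-4-oxocyclohex-2-ene-1-carboxylate
Conditions: [Ir(cod)Cl]2 (2 mol %), chiral phosphoramidite (4 mol %), CsF (1.2 equiv), ZnF2 (cat.), THF, 50 °C
Reagents that add atoms: none
Why: Ir-catalysed branched-selective allylic alkylation of the fluoride-released enolate (Hartwig–Helmchen type); the allyl-iridium attacks C5 anti to the C6 substituent (trans-5,6) and the ligand fixes the (2R) centre of the butenyl arm.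

Step 6
Reactants: 11 methyl (1R,5S,6R)-6-(but-1-en-2-yl)-5-[(2R)-but-3-en-2-yl]-1,2-dimethyl-4-oxocyclohex-2-ene-1-carboxylate
Product: 12 methyl (1R,3aR,4R,7aS)-3-ethyl-1,4,5-trimethyl-7-oxo-3a,4,7,7a-tetrahydro-1H-indene-4-carboxylate
Conditions: Grubbs II (5 mol %), CH2Cl2, 40 °C
Reagents that add atoms: none
Why: Ring-closing metathesis of the 1,1-disubstituted and monosubstituted alkenes closes the trisubstituted cyclopentene and locks the trans ring fusion; the electron-poor trisubstituted enone alkene stays out.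

Step 7
Reactants: 12 methyl (1R,3aR,4R,7aS)-3-ethyl-1,4,5-trimethyl-7-oxo-3a,4,7,7a-tetrahydro-1H-indene-4-carboxylate
Product: 13 methyl (1R,3aR,4R,5R,7aS)-3-ethyl-1,4,5-trimethyl-7-oxo-5-(4,4,5,5-tetramethyl-1,3,2-dioxaborolan-2-yl)-3a,4,5,6,7,7a-hexahydro-1H-indene-4-carboxylate
Conditions: B2pin2 (1.2 equiv), CuCl (10 mol %), DPEphos (10 mol %), NaOtBu (15 mol %), MeOH (2 equiv), THF, 0 °C
Reagents that add atoms: bis(pinacolato)diboron, CC1(C)OB(OC1(C)C)B1OC(C)(C)C(C)(C)O1
Why: Cu-catalysed conjugate borylation (Yun–Hoveyda β-boration); the small Cu–Bpin adds axially to C5 of the rigid trans-fused enone, anti to the axial C4 methyl and syn to H-3a (C5 = R), and the weakly basic, cold conditions leave the α-keto ring-fusion centre C7a alone.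

Step 8
Reactants: 13 methyl (1R,3aR,4R,5R,7aS)-3-ethyl-1,4,5-trimethyl-7-oxo-5-(4,4,5,5-tetramethyl-1,3,2-dioxaborolan-2-yl)-3a,4,5,6,7,7a-hexahydro-1H-indene-4-carboxylate
Product: 15 methyl (1R,3aR,4R,5R,7aS)-3-ethyl-1,4,5-trimethyl-5-(4,4,5,5-tetramethyl-1,3,2-dioxaborolan-2-yl)-7-{[(trifluoromethyl)sulfonyl]oxy}-3a,4,5,7a-tetrahydro-1H-indene-4-carboxylate, via potassium C6=C7 enolate 14 (not isolated)
Conditions: KHMDS, THF, −78 °C; then PhNTf2, −78 → 0 °C
Reagents that add atoms: N-phenylbis(trifluoromethanesulfonimide), O=S(=O)(N(c1ccccc1)S(=O)(=O)C(F)(F)F)C(F)(F)F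
Why: Kinetic deprotonation at the C6 methylene rather than the C7a methine, then O-triflation, gives the C6=C7 enol triflate without touching a stereocentre.

Step 9
Reactants: 15 methyl (1R,3aR,4R,5R,7aS)-3-ethyl-1,4,5-trimethyl-5-(4,4,5,5-tetramethyl-1,3,2-dioxaborolan-2-yl)-7-{[(trifluoromethyl)sulfonyl]oxy}-3a,4,5,7a-tetrahydro-1H-indene-4-carboxylate
Product: 16 methyl (1R,3aR,4R,5R,7aS)-3-ethyl-1,4,5,7-tetramethyl-5-(4,4,5,5-tetramethyl-1,3,2-dioxaborolan-2-yl)-3a,4,5,7a-tetrahydro-1H-indene-4-carboxylate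
Conditions: Me2Zn (1.5 equiv), Pd(PPh3)4 (5 mol %), THF, 50 °C
Reagents that add atoms: dimethylzinc, C[Zn]C
Why: Negishi cross-coupling of the alkenyl triflate puts the C7 methyl on the C6=C7 double bond; the tertiary alkyl boronic ester does not transmetalate.

Step 10
Reactants: 17 phenylacetylene
Product: 19 [(E)-2-iodoethenyl]benzene, via chloridobis(cyclopentadienyl)[(E)-2-phenylethenyl]zirconium 18 (not isolated)
Conditions: Cp2Zr(H)Cl, THF, 25 °C; then I2, 0 °C
Reagents that add atoms: iodine, II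
Why: syn-Hydrozirconation (Schwartz) places zirconium on the terminal carbon, and iodinolysis with retention gives the E-alkenyl iodide.

Step 11
Reactants: 19 [(E)-2-iodoethenyl]benzene; 20 ethynylmagnesium bromide
Product: 22 [(E)-but-1-en-3-yn-1-yl]benzene, via ethynylzinc bromide 21 (not isolated)
Conditions: ZnBr2, THF, 0 °C; then 19, Pd(PPh3)4 (3 mol %), 25 °C
Reagents that add atoms: none
Why: Negishi alkynylation of the alkenyl iodide proceeds with retention of the E geometry.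

Step 12
Reactants: 22 [(E)-but-1-en-3-yn-1-yl]benzene
Product: 24 [(1E,3E)-4-iodo-3-methylbuta-1,3-dien-1-yl]benzene, via dimethyl[(1E,3E)-2-methyl-4-phenylbuta-1,3-dien-1-yl]alane 23 (not isolated)
Conditions: Me3Al (2 equiv), Cp2ZrCl2 (0.25 equiv), CH2Cl2, 0 → 25 °C; then I2, THF, −30 °C
Reagents that add atoms: trimethylaluminium, C[Al](C)C; iodine, II
Why: Negishi Zr-catalysed syn-carboalumination of the terminal alkyne (methyl to the internal carbon), then iodinolysis with retention, gives the E-trisubstituted alkenyl iodide.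

Step 13
Reactants: 16 methyl (1R,3aR,4R,5R,7aS)-3-ethyl-1,4,5,7-tetramethyl-5-(4,4,5,5-tetramethyl-1,3,2-dioxaborolan-2-yl)-3a,4,5,7a-tetrahydro-1H-indene-4-carboxylate; 24 [(1E,3E)-4-iodo-3-methylbuta-1,3-dien-1-yl]benzene
Product: 28 methyl (1R,3aR,4R,5S,7aS)-3-ethyl-1,4,5,7-tetramethyl-5-[(1E,3E)-2-methyl-4-phenylbuta-1,3-dien-1-yl]-3a,4,5,7a-tetrahydro-1H-indene-4-carboxylate, via [(1E,3E)-2-methyl-4-phenylbuta-1,3-dien-1-yl]lithium 25 (not isolated), via lithium dienylboronate complex 26 (not isolated), via β-(phenylselanyl)alkylboronic ester 27 (not isolated)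
Conditions: 24, t-BuLi (2 equiv), Et2O, −78 °C; then 16, THF, −78 → 0 °C; then PhSeCl (1.0 equiv), THF/CF3CH2OH, −78 °C; then mCPBA (1.05 equiv), −45 °C → rt
Reagents that add atoms: none
Why: Proposed new method: a selenium-mediated Zweifel-type coupling in which ring carbon C5 undergoes a 1,2-shift from boron to the dienyl carbon; the dienyllithium adds to the tertiary Bpin (faster at −78 °C than attack on the doubly neopentyl ester), PhSe+ activates the electron-rich alkenyl–boron unit at C2′, C5 migrates to C1′ anti to selenium with retention at C5 (a 1,2-metallate rearrangement, intramolecular and so tolerant of the neighbouring quaternary C4), and boron-assisted selenoxide syn-elimination then gives the alkene with the geometry of the lithium compound, so the dienyl group takes the place of boron (C5 becomes S only through CIP priorities) and the side chain is 1E,3E; the closest known reactions are the Zweifel olefination and its PhSeCl/mCPBA variant on boronic esters with simple alkenyllithiums, not yet shown for a 1,3-dienyllithium or next to a quaternary stereocentre.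

Step 14
Reactants: 28 methyl (1R,3aR,4R,5S,7aS)-3-ethyl-1,4,5,7-tetramethyl-5-[(1E,3E)-2-methyl-4-phenylbuta-1,3-dien-1-yl]-3a,4,5,7a-tetrahydro-1H-indene-4-carboxylate
Product: 29 zyggomphic acid B [(1R,3aR,4R,5S,7aS)-3-ethyl-1,4,5,7-tetramethyl-5-[(1E,3E)-2-methyl-4-phenylbuta-1,3-dien-1-yl]-3a,4,5,7a-tetrahydro-1H-indene-4-carboxylic acid]
Conditions: LiI (6 equiv), EtOAc, reflux; then 1 M HCl
Reagents that add atoms: none
Why: SN2 dealkylation at the ester methyl group (nucleophilic ester cleavage) frees the doubly neopentyl acid without touching the diene or any stereocentre.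

**Compound list**

1 | methyl acetoacetate | COC(=O)CC(C)=O | starting material
2 | methyl 2-methyl-3-oxobutanoate (racemic) | COC(=O)C(C)C(C)=O | intermediate
3 | but-3-en-2-one | CC(=O)C=C | starting material
4 | methyl (2R)-2-acetyl-2-methyl-5-oxohexanoate | CC(=O)CC[C@@](C(C)=O)(C)C(=O)OC | intermediate
5 | methyl (1R)-1,2-dimethyl-4-oxocyclohex-2-ene-1-carboxylate | CC1=CC(=O)CC[C@@]1(C)C(=O)OC | intermediate
6 | methyl (1R)-1,2-dimethyl-4-oxocyclohexa-2,5-diene-1-carboxylate | CC1=CC(=O)C=C[C@@]1(C)C(=O)OC | intermediate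
7 | 2-bromobut-1-ene | CCC(Br)=C | starting material
8 | (but-1-en-2-yl)magnesium bromide | CCC(=C)[Mg]Br | intermediate
9 | methyl (1R,6R)-6-(but-1-en-2-yl)-1,2-dimethyl-4-[(trimethylsilyl)oxy]cyclohexa-2,4-diene-1-carboxylate | C[Si](C)(C)OC1=C[C@H](C(CC)=C)[C@@](C)(C(=O)OC)C(C)=C1 | intermediate
10 | (E)-but-2-en-1-yl acetate | C/C=C/COC(C)=O | starting material
11 | methyl (1R,5S,6R)-6-(but-1-en-2-yl)-5-[(2R)-but-3-en-2-yl]-1,2-dimethyl-4-oxocyclohex-2-ene-1-carboxylate | O=C1C=C(C)[C@](C)(C(=O)OC)[C@@H](C(CC)=C)[C@@H]1[C@H](C)C=C | intermediate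
12 | methyl (1R,3aR,4R,7aS)-3-ethyl-1,4,5-trimethyl-7-oxo-3a,4,7,7a-tetrahydro-1H-indene-4-carboxylate | CCC1=C[C@@H](C)[C@@H]2C(=O)C=C(C)[C@](C)(C(=O)OC)[C@@H]12 | intermediate
13 | methyl (1R,3aR,4R,5R,7aS)-3-ethyl-1,4,5-trimethyl-7-oxo-5-(4,4,5,5-tetramethyl-1,3,2-dioxaborolan-2-yl)-3a,4,5,6,7,7a-hexahydro-1H-indene-4-carboxylate | CCC1=C[C@@H](C)[C@@H]2C(=O)C[C@](C)(B3OC(C)(C)C(C)(C)O3)[C@](C)(C(=O)OC)[C@@H]12 | intermediate
14 | potassium C6=C7 enolate of 13: potassium (1R,3aR,4R,5R,7aS)-3-ethyl-4-(methoxycarbonyl)-1,4,5-trimethyl-5-(4,4,5,5-tetramethyl-1,3,2-dioxaborolan-2-yl)-3a,4,5,7a-tetrahydro-1H-inden-7-olate | [K+].CCC1=C[C@@H](C)[C@@H]2C([O-])=C[C@](C)(B3OC(C)(C)C(C)(C)O3)[C@](C)(C(=O)OC)[C@@H]12 | intermediate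
15 | methyl (1R,3aR,4R,5R,7aS)-3-ethyl-1,4,5-trimethyl-5-(4,4,5,5-tetramethyl-1,3,2-dioxaborolan-2-yl)-7-{[(trifluoromethyl)sulfonyl]oxy}-3a,4,5,7a-tetrahydro-1H-indene-4-carboxylate | CCC1=C[C@@H](C)[C@@H]2C(OS(=O)(=O)C(F)(F)F)=C[C@](C)(B3OC(C)(C)C(C)(C)O3)[C@](C)(C(=O)OC)[C@@H]12 | intermediate
16 | methyl (1R,3aR,4R,5R,7aS)-3-ethyl-1,4,5,7-tetramethyl-5-(4,4,5,5-tetramethyl-1,3,2-dioxaborolan-2-yl)-3a,4,5,7a-tetrahydro-1H-indene-4-carboxylate | CCC1=C[C@@H](C)[C@@H]2C(C)=C[C@](C)(B3OC(C)(C)C(C)(C)O3)[C@](C)(C(=O)OC)[C@@H]12 | intermediate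
17 | phenylacetylene | C#Cc1ccccc1 | starting material
18 | chloridobis(cyclopentadienyl)[(E)-2-phenylethenyl]zirconium | Cl[Zr](/C=C/c1ccccc1)(C1C=CC=C1)C1C=CC=C1 | intermediate
19 | [(E)-2-iodoethenyl]benzene | I/C=C/c1ccccc1 | intermediate
20 | ethynylmagnesium bromide | C#C[Mg]Br | starting material
21 | ethynylzinc bromide | C#C[Zn]Br | intermediate
22 | [(E)-but-1-en-3-yn-1-yl]benzene | C#C/C=C/c1ccccc1 | intermediate
23 | dimethyl[(1E,3E)-2-methyl-4-phenylbuta-1,3-dien-1-yl]alane | C[Al](C)/C=C(C)/C=C/c1ccccc1 | intermediate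
24 | [(1E,3E)-4-iodo-3-methylbuta-1,3-dien-1-yl]benzene | I/C=C(C)/C=C/c1ccccc1 | intermediate
25 | [(1E,3E)-2-methyl-4-phenylbuta-1,3-dien-1-yl]lithium | [Li]/C=C(C)/C=C/c1ccccc1 | intermediate
26 | lithium dienylboronate complex: the pinacol borate anion in which boron carries C5 of 16 (configuration kept, 5R) and the (1E,3E)-2-methyl-4-phenylbuta-1,3-dien-1-yl group; lithium counter-ion | [Li+].CCC1=C[C@@H](C)[C@@H]2C(C)=C[C@](C)([B-]3(/C=C(C)/C=C/c4ccccc4)OC(C)(C)C(C)(C)O3)[C@](C)(C(=O)OC)[C@@H]12 | intermediate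
27 | β-(phenylselanyl)alkylboronic ester: methyl (1R,3aR,4R,5S,7aS)-3-ethyl-1,4,5,7-tetramethyl-5-[(1R,2S,3E)-2-methyl-4-phenyl-2-(phenylselanyl)-1-(4,4,5,5-tetramethyl-1,3,2-dioxaborolan-2-yl)but-3-en-1-yl]-3a,4,5,7a-tetrahydro-1H-indene-4-carboxylate (anti adduct of C5 and PhSe; the 1′S,2′R anti adduct from the other alkene face gives the same alkene) | CCC1=C[C@@H](C)[C@@H]2C(C)=C[C@](C)([C@@H](B3OC(C)(C)C(C)(C)O3)[C@](C)([Se]c3ccccc3)/C=C/c3ccccc3)[C@](C)(C(=O)OC)[C@@H]12 | intermediate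
28 | methyl (1R,3aR,4R,5S,7aS)-3-ethyl-1,4,5,7-tetramethyl-5-[(1E,3E)-2-methyl-4-phenylbuta-1,3-dien-1-yl]-3a,4,5,7a-tetrahydro-1H-indene-4-carboxylate | CCC1=C[C@@H](C)[C@@H]2C(C)=C[C@](C)(/C=C(C)/C=C/c3ccccc3)[C@](C)(C(=O)OC)[C@@H]12 | intermediate
29 | zyggomphic acid B, (1R,3aR,4R,5S,7aS)-3-ethyl-1,4,5,7-tetramethyl-5-[(1E,3E)-2-methyl-4-phenylbuta-1,3-dien-1-yl]-3a,4,5,7a-tetrahydro-1H-indene-4-carboxylic acid | CCC1=C[C@@H](C)[C@@H]2C(C)=C[C@](C)(/C=C(C)/C=C/c3ccccc3)[C@](C)(C(=O)O)[C@@H]12 | target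

**Step count**

Total: 14 steps. Longest linear sequence: 11 steps (1–9, 13, 14); the side chain takes 3 (10–12).

**Three steps most likely to fail, with fallbacks**

Step 13 (the proposed new coupling). The hindered tertiary boronic ester next to a quaternary carbon may not form the ate complex. The allylic selenoxide may also undergo a [2,3]-shift before the boron-assisted elimination, or the alkene geometry may be lost. The fallback uses known chemistry. It sets out from enone 12 and uses alane 23 (made from 22 as in step 12, without the iodine quench). Cu(I)-catalysed conjugate addition of 23 to 12 (CuTC, phosphoramidite or NHC ligand, Et2O, −30 °C; alkenylalane additions to 3-methylcyclohexenones are known) occurs from the same axial face. It gives the aluminium enolate methyl (1R,3aR,4R,5S,7aS)-7-[(dimethylalumanyl)oxy]-3-ethyl-1,4,5-trimethyl-5-[(1E,3E)-2-methyl-4-phenylbuta-1,3-dien-1-yl]-3a,4,5,7a-tetrahydro-1H-indene-4-carboxylate F1. F1 is activated in the flask with MeLi and O-triflated with PhNTf2 to give methyl (1R,3aR,4R,5S,7aS)-3-ethyl-1,4,5-trimethyl-5-[(1E,3E)-2-methyl-4-phenylbuta-1,3-dien-1-yl]-7-{[(trifluoromethyl)sulfonyl]oxy}-3a,4,5,7a-tetrahydro-1H-indene-4-carboxylate F2. Negishi methylation of F2 under the conditions of step 9 gives 28, where the route is rejoined before step 14.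

Step 4 (facial selectivity of the cuprate addition to the dienone). If addition anti to the ester is not selective, the face is put under catalyst control. The fallback sets out from 6 and 8. Grignard 8 is quenched with 2-isopropoxy-4,4,5,5-tetramethyl-1,3,2-dioxaborolane to give 2-(but-1-en-2-yl)-4,4,5,5-tetramethyl-1,3,2-dioxaborolane F3. Rh(I)/chiral diene-catalysed Hayashi–Miyaura 1,4-addition of F3 to 6 (aqueous KOH, dioxane) gives methyl (1R,6R)-6-(but-1-en-2-yl)-1,2-dimethyl-4-oxocyclohex-2-ene-1-carboxylate F4. Kinetic α′-deprotonation of F4 with LDA (THF, −78 °C) gives the cross-conjugated dienolate lithium (3R,4R)-3-(but-1-en-2-yl)-4-(methoxycarbonyl)-4,5-dimethylcyclohexa-1,5-dien-1-olate F5. Silylation of F5 with TMSCl gives 9, where the route is rejoined before step 5.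

Step 8 (regiochemistry of enolisation, C6 methylene against C7a methine, and base-induced epimerisation of C7a to the cis-fused ring system in steps 7 and 8). The fallback sets out from 12 and avoids both the basic borylation and the deprotonation. Pt(0)-catalysed 1,4-diboration of the enone with B2pin2 (toluene, 80 °C, base-free) gives the boron enolate methyl (1R,3aR,4R,5R,7aS)-3-ethyl-1,4,5-trimethyl-5-(4,4,5,5-tetramethyl-1,3,2-dioxaborolan-2-yl)-7-[(4,4,5,5-tetramethyl-1,3,2-dioxaborolan-2-yl)oxy]-3a,4,5,7a-tetrahydro-1H-indene-4-carboxylate F6, with the C6=C7 enolate fixed by the addition. MeLi (1 equiv, THF, −78 °C) cleaves the O–B bond and gives the enolate lithium (1R,3aR,4R,5R,7aS)-3-ethyl-4-(methoxycarbonyl)-1,4,5-trimethyl-5-(4,4,5,5-tetramethyl-1,3,2-dioxaborolan-2-yl)-3a,4,5,7a-tetrahydro-1H-inden-7-olate F7. PhNTf2 turns F7 into 15, where the route is rejoined before step 9.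

Further compounds
F1 | step 13 | methyl (1R,3aR,4R,5S,7aS)-7-[(dimethylalumanyl)oxy]-3-ethyl-1,4,5-trimethyl-5-[(1E,3E)-2-methyl-4-phenylbuta-1,3-dien-1-yl]-3a,4,5,7a-tetrahydro-1H-indene-4-carboxylate | CCC1=C[C@@H](C)[C@@H]2C(O[Al](C)C)=C[C@](C)(/C=C(C)/C=C/c3ccccc3)[C@](C)(C(=O)OC)[C@@H]12
F2 | step 13 | methyl (1R,3aR,4R,5S,7aS)-3-ethyl-1,4,5-trimethyl-5-[(1E,3E)-2-methyl-4-phenylbuta-1,3-dien-1-yl]-7-{[(trifluoromethyl)sulfonyl]oxy}-3a,4,5,7a-tetrahydro-1H-indene-4-carboxylate | CCC1=C[C@@H](C)[C@@H]2C(OS(=O)(=O)C(F)(F)F)=C[C@](C)(/C=C(C)/C=C/c3ccccc3)[C@](C)(C(=O)OC)[C@@H]12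
F3 | step 4 | 2-(but-1-en-2-yl)-4,4,5,5-tetramethyl-1,3,2-dioxaborolane | CCC(=C)B1OC(C)(C)C(C)(C)O1
F4 | step 4 | methyl (1R,6R)-6-(but-1-en-2-yl)-1,2-dimethyl-4-oxocyclohex-2-ene-1-carboxylate | O=C1C=C(C)[C@](C)(C(=O)OC)[C@@H](C(CC)=C)C1
F5 | step 4 | lithium (3R,4R)-3-(but-1-en-2-yl)-4-(methoxycarbonyl)-4,5-dimethylcyclohexa-1,5-dien-1-olate | [Li+].[O-]C1=C[C@H](C(CC)=C)[C@@](C)(C(=O)OC)C(C)=C1
F6 | step 8 | methyl (1R,3aR,4R,5R,7aS)-3-ethyl-1,4,5-trimethyl-5-(4,4,5,5-tetramethyl-1,3,2-dioxaborolan-2-yl)-7-[(4,4,5,5-tetramethyl-1,3,2-dioxaborolan-2-yl)oxy]-3a,4,5,7a-tetrahydro-1H-indene-4-carboxylate | CCC1=C[C@@H](C)[C@@H]2C(OB3OC(C)(C)C(C)(C)O3)=C[C@](C)(B3OC(C)(C)C(C)(C)O3)[C@](C)(C(=O)OC)[C@@H]12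
F7 | step 8 | lithium (1R,3aR,4R,5R,7aS)-3-ethyl-4-(methoxycarbonyl)-1,4,5-trimethyl-5-(4,4,5,5-tetramethyl-1,3,2-dioxaborolan-2-yl)-3a,4,5,7a-tetrahydro-1H-inden-7-olate | [Li+].CCC1=C[C@@H](C)[C@@H]2C([O-])=C[C@](C)(B3OC(C)(C)C(C)(C)O3)[C@](C)(C(=O)OC)[C@@H]12
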